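If each E charged begins one chain and G begins none, the average chain length is the share of Q turned into X times the length scale, cQ/cE, here 40.0.

the same everywhere: Q 0.40 M

|  | G | E | remark | time |
|---|---|---|---|---|
| eta | 0.010 M | 10 mM | run made earlier |  |
| zeta | 0.040 M | 10 mM | run made earlier |  |
| epsilon | 0.020 M | 20 mM | run made earlier |  |
| grey | 0.0200 M | 10 mM |  | 12 h |
| blue | 0.0200 M | 10 mM |  | 40 h |

| run | time / h | X / % |
|---|---|---|
| eta | 1.33 | 2.7 |
| eta | 2.50 | 6.7 |
| eta | 4.00 | 12.5 |
| eta | 5.00 | 16.7 |
| eta | 6.00 | 19.9 |
| eta | 8.00 | 29.2 |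
| zeta | 0.500 | 0.9 |
| zeta | 1.33 | 1.6 |
| zeta | 2.50 | 5.2 |
| zeta | 4.00 | 10.8 |
| zeta | 6.00 | 18.5 |
| zeta | 8.00 | 26.0 |
| epsilon | 1.33 | 4.5 |
| epsilon | 3.00 | 14.3 |
| epsilon | 4.00 | 21.4 |
| epsilon | 6.00 | 33.7 |
| epsilon | 8.00 | 42.5 |

(standard deviation of a reading: 0.5 percentage points)

* which of the two ends with the longer chains by the average number of monomer units in a chain (chains begun, living or dead) ("neither" if they lie within 10%) (grey / blue / neither)
* average number of monomer units in a chain (chains begun, living or dead) at the end, grey
* average number of monomer units in a chain (chains begun, living or dead) at the end, blue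

Minutes of the meeting on grey and blue. One member reported that eta and zeta gained 17 percentage points and 15 points between 4.00 h and 8.00 h, with G at 0.010 M and 0.040 M. Another reported that epsilon, with 20 mM of E, gained 21 points over those hours. She took the growing ends to follow E. So I counted one chain per E, which the readings cannot show.

I then solved both ends and joined them. Epsilon's gain fell from 0.0710 /h to 0.0440 /h, as shares of charged Q. A straight line through these reaches zero at a ceiling of X, read as 71.1%. The Q left at such a ceiling is the equilibrium monomer concentration. Eta's approach to that ceiling gives 0.0839 /h. So I expected X of 41.1% in grey and 68.2% in blue, hence lengths 16.5 and 27.3.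

The forecast chose blue, with 7 (5.5 to 10) for grey and 11.5 (8.5 to 16) for blue, on a chain count unlike mine: “Chains are guessed as 20 mM from G plus initiator-derived chains”.

The flask gives blue, with 16.2 for grey and 24.0 for blue.

    G + Q → J (k = 0.0590 /M/min)
    X + L → Q + L, rate k2*[L] as long as [X] is above zero (k = 0.0260 /min)
    Q + L → X + L, rate k3*[L]*[Q] (k = 0.190 /M/min)
    E ⇌ D (K = 0.390, k = 0.00560 /min)
    Q + D → L + X (k = 0.400 /M/min)

Blue holds X at 59.9%, and the length scale turns that share into 24.0. A neighbour of blue with 0.0040 M of E has the scale 100 and X of 49.6%, which gives 49.6, and it stores 49.6. Blue has come to rest: at 40.0 h, X is made 1.03 times as fast as it is used up. Ten times the time moves its X from 59.9% to 60.8% and its length from 24.0 to 24.3. Grey is still moving at 12.0 h, with X at 39.3% and length 16.2. At 120 h it holds X of 60.8% and length 24.3.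

Readings and results were computed from invented constants; the scatter is artificial.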